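**Retrosynthetic overview**

1. Target numbering (1S,2S,3R, all-trans): C1 = CH(aryl), C2 and C3 = CH(CH3), C4 = CH2, ring A = C4a–C8a with methoxy groups on C6 and C7, ring B = the saturated ring. The C4 methylene is carried as a ketone and removed by hydrogenolysis in the last step.
2. Key disconnection: C4–C4a and C1–C8a together, giving veratrole and an all-trans γ-aryl-α,β-dimethyl-γ-butyrolactone. A one-pot Friedel–Crafts alkylation/acylation closes ring B, the only ring formed in the route (ring A and the pendant aryl ring are bought as veratrole and veratraldehyde), and sets C1.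
3. Enabling feature: ring A is a 1,2-dimethoxybenzene whose fusion carbons C8a and C4a lie para to the C6 and C7 methoxy groups, the two equivalent, most nucleophilic carbons of veratrole. The C1 aryl group is the same 3,4-dimethoxyphenyl unit, so C1 passes through a CH(aryl)2 stage with two identical aryl groups and the benzylic configuration of the lactone is irrelevant.
4. Lactone from veratraldehyde: catalytic asymmetric anti-crotylation (sets the C2 methyl centre, which controls C1 and C3), hydroboration–oxidation, oxidative lactonisation, trans-selective α-methylation.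

Key step: step 5

Assumption: the (R)-configured phosphoric acid of this family is taken to direct addition to the re face of aryl aldehydes, so its (S)-antipode is specified for the (1S,2S)-alcohol; if the sense proves opposite, the enantiomeric catalyst is used and nothing else changes.

**Route**

Step 1
Reactants: 1 3,4-dimethoxybenzaldehyde (veratraldehyde); 2 (E)-crotylboronic acid pinacol ester
Product: 4 (1S,2S)-1-(3,4-dimethoxyphenyl)-2-methylbut-3-en-1-ol, via pinacol borate ester 3 (not isolated)
Conditions: (S)-TRIP [(S)-3,3'-bis(2,4,6-triisopropylphenyl)-1,1'-binaphthyl-2,2'-diyl hydrogen phosphate] (5 mol %), 2 (1.2 equiv), toluene, 4 Å MS, –30 °C; aq. NaHCO3 work-up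
Reagents that add atoms: (E)-crotylboronic acid pinacol ester (compound 2), C/C=C/CB1OC(C)(C)C(C)(C)O1
Why: Chiral phosphoric acid-catalysed crotylboration of an aldehyde through a closed six-membered chair transition state: the (E)-geometry of 2 is translated into the anti relationship and the catalyst, hydrogen-bonded to the boronate oxygen, should expose the si face of the aldehyde, so that C1 (S) and C2 (S) are set together, and borate ester 3 is cleaved on aqueous work-up.

Step 2
Reactants: 4 (1S,2S)-1-(3,4-dimethoxyphenyl)-2-methylbut-3-en-1-ol
Product: 6 (1S,2S)-1-(3,4-dimethoxyphenyl)-2-methylbutane-1,4-diol, via bis-9-BBN adduct 5 (not isolated)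
Conditions: 9-BBN (9-borabicyclo[3.3.1]nonane, 2.2 equiv), THF, 0 °C → rt; then 3 M NaOH, 30% H2O2, 0 °C → rt
Reagents that add atoms: hydrogen peroxide, OO (oxygen of the new primary alcohol); 9-BBN, B1C2CCCC1CCC2 (adds boron to 5 only)
Why: Terminal-selective hydroboration of the monosubstituted alkene with the bulky 9-BBN (a second equivalent is consumed by the hydroxyl group) and alkaline peroxide oxidation of the C–B bond give the primary alcohol; no stereocentre is formed and neither existing one is at a reacting carbon.

Step 3
Reactants: 6 (1S,2S)-1-(3,4-dimethoxyphenyl)-2-methylbutane-1,4-diol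
Product: 8 (4S,5S)-5-(3,4-dimethoxyphenyl)-4-methyldihydrofuran-2(3H)-one, via lactol 7 (not isolated)
Conditions: TEMPO (2,2,6,6-tetramethylpiperidin-1-oxyl, 0.2 equiv), PhI(OAc)2 (2.5 equiv), CH2Cl2, rt
Reagents that add atoms: none
Why: Oxoammonium (TEMPO/PhI(OAc)2) oxidative lactonisation of a 1,4-diol: the primary alcohol is oxidised in preference to the secondary benzylic one, the aldehyde is captured as lactol 7 and this is oxidised on to the γ-lactone, with both stereocentres untouched.

Step 4
Reactants: 8 (4S,5S)-5-(3,4-dimethoxyphenyl)-4-methyldihydrofuran-2(3H)-one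
Product: 10 (3S,4S,5S)-5-(3,4-dimethoxyphenyl)-3,4-dimethyldihydrofuran-2(3H)-one, via lithium enolate 9 (not isolated)
Conditions: LiN(iPr)2 (1.1 equiv), THF, –78 °C; MeI (2 equiv), –78 → –40 °C
Reagents that add atoms: iodomethane, CI; LiN(iPr)2, [Li]N(C(C)C)C(C)C (supplies the lithium of 9 only)
Why: Kinetic alkylation of a γ-butyrolactone enolate: iodomethane should attack enolate 9 on the face anti to the adjacent C4 methyl group, giving the 3,4-trans (all-trans) lactone, and any cis isomer is not fatal because this centre becomes epimerisable again in ketone 13.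

Step 5
Reactants: 10 (3S,4S,5S)-5-(3,4-dimethoxyphenyl)-3,4-dimethyldihydrofuran-2(3H)-one; 11 1,2-dimethoxybenzene (veratrole)
Product: 13 (2S,3R,4S)-4-(3,4-dimethoxyphenyl)-6,7-dimethoxy-2,3-dimethyl-3,4-dihydronaphthalen-1(2H)-one, via diaryl acid 12 (not isolated)
Conditions: 11 (2 equiv), CF3SO3H (8 equiv), CH2Cl2, –20 °C (alkylation) → rt (ring closure), one pot
Reagents that add atoms: veratrole (compound 11), COc1ccccc1OC
Why: Protonation of lactone 10 ionises the benzylic C5–O bond to a para-methoxy-stabilised benzylic cation, which alkylates veratrole para to a methoxy group to give acid 12; the protonated carboxyl group of 12 then loses water to an acylium ion that acylates an aryl ring ortho to the new C–C bond and para to the other methoxy group, so that both ring-fusion bonds are made in one flask. The closest known reaction type is the one-pot Friedel–Crafts alkylation/acylation of arenes with γ-aryl-γ-butyrolactones to 4-aryl-1-tetralones in strong acid. Ring B is closed by a 6-exo intramolecular Friedel–Crafts acylation (exo with respect to the acyl C=O), while ring A and the pendant ring are delivered intact. The only new stereocentre, C4 of 13 (C1 of the target), arises because the two aryl groups on the CH(aryl)2 carbon of 12 are constitutionally identical but diastereotopic, so closure onto either gives the same constitution: the chair-like transition state that keeps the C3 methyl group and the non-reacting aryl group equatorial should be preferred and gives the 3,4-trans product, while C2, now alpha to the ketone, can equilibrate by enolisation to the thermodynamically preferred 2,3-trans arrangement. The step needs regioselectivity (secured because each bond forms para to a methoxy group and the alternatives are flanked ortho positions), ring closure faster than acylation of excess veratrole (secured by intramolecularity) and retention of the C4 methyl configuration of 10 next to the cation (secured by low temperature and rapid capture by excess veratrole).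

Step 6
Reactants: 13 (2S,3R,4S)-4-(3,4-dimethoxyphenyl)-6,7-dimethoxy-2,3-dimethyl-3,4-dihydronaphthalen-1(2H)-one
Product: 15 galbulin [(1S,2S,3R)-1-(3,4-dimethoxyphenyl)-6,7-dimethoxy-2,3-dimethyl-1,2,3,4-tetrahydronaphthalene], via benzylic alcohol 14 (not isolated)
Conditions: H2 (4 bar), Pd/C (10% palladium on carbon), AcOH, cat. HClO4, rt
Reagents that add atoms: none
Why: Acid-assisted catalytic hydrogenolysis of an aryl ketone on an electron-rich ring, through benzylic alcohol 14, to the methylene group; no stereocentre is created and the three existing ones are spectators.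

**Compound list**

1 | 3,4-dimethoxybenzaldehyde (veratraldehyde) | COc1ccc(C=O)cc1OC | starting material
2 | (E)-crotylboronic acid pinacol ester | C/C=C/CB1OC(C)(C)C(C)(C)O1 | starting material
3 | pinacol borate ester of alcohol 4 | CC1(C)OB(O[C@H](c2ccc(OC)c(OC)c2)[C@@H](C)C=C)OC1(C)C | intermediate (not isolated)
4 | (1S,2S)-1-(3,4-dimethoxyphenyl)-2-methylbut-3-en-1-ol | O[C@H](c1ccc(OC)c(OC)c1)[C@@H](C)C=C | intermediate
5 | bis-9-BBN adduct of 4 (terminal alkylborane and O-borinate) | C[C@@H](CCB1C2CCCC1CCC2)[C@H](OB1C2CCCC1CCC2)c1ccc(OC)c(OC)c1 | intermediate (not isolated)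
6 | (1S,2S)-1-(3,4-dimethoxyphenyl)-2-methylbutane-1,4-diol | O[C@H](c1ccc(OC)c(OC)c1)[C@@H](C)CCO | intermediate
7 | (4S,5S)-5-(3,4-dimethoxyphenyl)-4-methyltetrahydrofuran-2-ol (lactol, anomeric mixture) | OC1O[C@H](c2ccc(OC)c(OC)c2)[C@@H](C)C1 | intermediate (not isolated)
8 | (4S,5S)-5-(3,4-dimethoxyphenyl)-4-methyldihydrofuran-2(3H)-one | O=C1O[C@H](c2ccc(OC)c(OC)c2)[C@@H](C)C1 | intermediate
9 | lithium enolate of lactone 8 | [Li]OC1=C[C@H](C)[C@@H](c2ccc(OC)c(OC)c2)O1 | intermediate (not isolated)
10 | (3S,4S,5S)-5-(3,4-dimethoxyphenyl)-3,4-dimethyldihydrofuran-2(3H)-one | O=C1O[C@H](c2ccc(OC)c(OC)c2)[C@@H](C)[C@@H]1C | intermediate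
11 | 1,2-dimethoxybenzene (veratrole) | COc1ccccc1OC | starting material
12 | (2S,3R)-4,4-bis(3,4-dimethoxyphenyl)-2,3-dimethylbutanoic acid | OC(=O)[C@@H](C)[C@H](C)C(c1ccc(OC)c(OC)c1)c1ccc(OC)c(OC)c1 | intermediate (not isolated)
13 | (2S,3R,4S)-4-(3,4-dimethoxyphenyl)-6,7-dimethoxy-2,3-dimethyl-3,4-dihydronaphthalen-1(2H)-one | COc1ccc([C@H]2c3cc(OC)c(OC)cc3C(=O)[C@@H](C)[C@@H]2C)cc1OC | intermediate
14 | (2S,3R,4S)-4-(3,4-dimethoxyphenyl)-6,7-dimethoxy-2,3-dimethyl-1,2,3,4-tetrahydronaphthalen-1-ol (C1 epimers) | COc1ccc([C@H]2c3cc(OC)c(OC)cc3C(O)[C@@H](C)[C@@H]2C)cc1OC | intermediate (not isolated)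
15 | galbulin, (1S,2S,3R)-1-(3,4-dimethoxyphenyl)-6,7-dimethoxy-2,3-dimethyl-1,2,3,4-tetrahydronaphthalene | COc1ccc([C@H]2c3cc(OC)c(OC)cc3C[C@@H](C)[C@@H]2C)cc1OC | target

**Step count and risks**

Total steps: 6. Longest linear sequence: 6 steps (from veratraldehyde 1).

Steps most likely to fail:

Step 5 (key step). Three processes could defeat it: reversible proton loss from the benzylic cation before veratrole captures it, which would erode the C4 methyl configuration of 10 and racemise the series; weak discrimination between the two diastereotopic aryl groups in the ring closure, which would give the C4 epimer of 13; and acylation of excess veratrole in place of ring closure. The fallback sets out from 10, comes back to the route at 15 and makes step 6 unnecessary. Ring B is closed instead by attack of ring A on a benzylic cation at C1 of the target, the biosynthesis-like closure. Reduction of 10 with iBu2AlH (CH2Cl2, –78 °C) should give the lactol (3S,4S,5S)-5-(3,4-dimethoxyphenyl)-3,4-dimethyltetrahydrofuran-2-ol F1. Addition of 3,4-(MeO)2C6H3MgBr (3 equiv, THF, 0 °C → rt) to its open hydroxy-aldehyde form should give the diol (1S,2S,3S)-1,4-bis(3,4-dimethoxyphenyl)-2,3-dimethylbutane-1,4-diol F2 as a mixture of C4 epimers. Hydrogenolysis of both benzylic C–O bonds (H2, Pd(OH)2/C, EtOH, rt) should give (2R,3R)-1,4-bis(3,4-dimethoxyphenyl)-2,3-dimethylbutane F3, whose C2-symmetric core makes its two benzylic CH2 groups equivalent. DDQ (2,3-dichloro-5,6-dicyano-1,4-benzoquinone, 1.1 equiv) in CF3CO2H/CH2Cl2 at 0 °C should then remove a hydride from one benzylic position para to methoxy, and the cation should be captured by the other ring para to its own methoxy group, a closure expected to place the aryl group trans to the neighbouring methyl group and so to give 15.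

Step 6. Acid-promoted loss of water from benzylic alcohol 14 toward the ring alkene, followed by unselective hydrogenation, would scramble the adjacent methyl-bearing centre; the reduction could also stall at the alcohol stage on this electron-rich ketone. The fallback sets out from 13 and comes back at 15. It replaces hydrogenolysis by a Wolff–Kishner reduction (N2H4·H2O, KOH, diethylene glycol, 130 → 200 °C), which proceeds through the hydrazone (2S,3R,4S)-4-(3,4-dimethoxyphenyl)-6,7-dimethoxy-2,3-dimethyl-3,4-dihydronaphthalen-1(2H)-one hydrazone F4 and an anionic loss of nitrogen. No benzylic cation or alkene is involved, and any base-induced epimerisation alpha to the C=N bond can only move toward the preferred trans arrangement.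

Step 1. Facial discrimination by the phosphoric acid could be insufficient with this electron-rich, weakly electrophilic aldehyde, or an uncatalysed background crotylboration could compete; either would lower the enantiomeric purity of every later compound. The fallback sets out from 1 and comes back at 4. It changes the nucleophile from an allylboron reagent to a crotyl-iridium species generated catalytically by transfer hydrogenation: but-3-en-2-yl acetate, [Ir(cod)Cl]2, SEGPHOS (the antipode that delivers the (1S,2S)-alcohol), 4-cyano-3-nitrobenzoic acid, Cs2CO3, 2-propanol, THF, 70 °C. This anti-selective carbonyl crotylation should give 4 directly.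

**Further compounds**

F1 | step 5 | (3S,4S,5S)-5-(3,4-dimethoxyphenyl)-3,4-dimethyltetrahydrofuran-2-ol (anomeric mixture) | OC1O[C@H](c2ccc(OC)c(OC)c2)[C@@H](C)[C@@H]1C
F2 | step 5 | (1S,2S,3S)-1,4-bis(3,4-dimethoxyphenyl)-2,3-dimethylbutane-1,4-diol (C4 epimers) | O[C@H](c1ccc(OC)c(OC)c1)[C@@H](C)[C@H](C)C(O)c1ccc(OC)c(OC)c1
F3 | step 5 | (2R,3R)-1,4-bis(3,4-dimethoxyphenyl)-2,3-dimethylbutane | COc1ccc(C[C@@H](C)[C@H](C)Cc2ccc(OC)c(OC)c2)cc1OC
F4 | step 6 | hydrazone of ketone 13 | COc1ccc([C@H]2c3cc(OC)c(OC)cc3C(=NN)[C@@H](C)[C@@H]2C)cc1OC
F0 | step 1 | none | none
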